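**Retrosynthetic overview**
1. The target, 2-henicosyl-5,7-dihydroxy-4H-chromen-4-one, is cut in its side chain between C4' and C5' (counted from ring C2). This gives stearic acid (C17 after loss of CO2) and 5-(chromon-2-yl)pentanoic acid (C4 tether after loss of CO2), to be joined by a mixed Kolbe (anodic decarboxylative radical) coupling.
2. Enabling feature: the chain on C2 of the 4H-chromen-4-one is unbranched and fully saturated, so C4' and C5' are plain primary CH2 groups, and C4' is three CH2 away from pyranone C2. Neither radical is stabilised or easily oxidised further, and the benzo-γ-pyrone with acetylated 5-O and 7-O is electron-poor and inert at the anode.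
3. The chromone acid comes from 2',4',6'-trihydroxyacetophenone and methyl adipoyl chloride: C-acylation of the polyanion makes the C2–C3 bond, and acid cyclodehydration closes the γ-pyrone ring (O1–C2). This is the only ring formed; the benzene ring is bought.
4. Order: pyranone ring (step 2), phenol acetylation (step 3), Kolbe coupling (step 4), deacetylation (step 5).

Key step: step 4

Remark: the target has no stereocentre and no stereogenic double bond, so it is achiral and no step needs stereocontrol.

**Step 1**
Reactants: 1 2',4',6'-trihydroxyacetophenone (anhydrous, dried from the commercial monohydrate); 2 methyl 6-chloro-6-oxohexanoate (methyl adipoyl chloride)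
Product: 4 methyl 6,8-dioxo-8-(2,4,6-trihydroxyphenyl)octanoate, via tetralithio polyanion 3 (not isolated)
Conditions: LiHMDS (4.2 equiv), THF, −78 → −10 °C; then 2 (1.05 equiv), −78 °C → rt; cold aq. HCl quench
Reagents that add atoms: none
Why: Claisen-type C-acylation of the lithium polyanion of a polyhydroxyacetophenone (three phenoxides plus the methyl ketone enolate) should take place at the enolate carbon, the most nucleophilic site, and at −78 °C the acid chloride of 2 reacts far faster than its methyl ester.

**Step 2**
Reactants: 4 methyl 6,8-dioxo-8-(2,4,6-trihydroxyphenyl)octanoate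
Product: 6 5-(5,7-dihydroxy-4-oxo-4H-chromen-2-yl)pentanoic acid, via chromone methyl ester 5 (not isolated)
Conditions: AcOH / 6 M aq. HCl (2:1), 100 °C
Reagents that add atoms: water, O
Why: Acid-catalysed cyclodehydration of the o-hydroxyaryl 1,3-diketone closes the γ-pyrone ring (the two ortho OH groups are equivalent, so only one chromone can form), and the same hot aqueous acid hydrolyses the remote methyl ester while the chromone, which alkali could open, is stable.

**Step 3**
Reactants: 6 5-(5,7-dihydroxy-4-oxo-4H-chromen-2-yl)pentanoic acid
Product: 8 5-(5,7-diacetoxy-4-oxo-4H-chromen-2-yl)pentanoic acid, via mixed acetic anhydride 7 (not isolated)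
Conditions: Ac2O (5 equiv), pyridine, DMAP (cat.), 0 °C → rt; then ice / 1 M HCl, 0 °C, 30 min
Reagents that add atoms: acetic anhydride, CC(=O)OC(C)=O; water, O (hydrolysis of 7 on work-up)
Why: DMAP-catalysed O-acetylation should cap both phenols, including the chelated 5-OH, so that no oxidisable phenol reaches the anode; the carboxyl group passes through the mixed anhydride, which cold dilute acid hydrolyses selectively because an anhydride is far more electrophilic than an aryl acetate.

**Step 4**
Reactants: 8 5-(5,7-diacetoxy-4-oxo-4H-chromen-2-yl)pentanoic acid; 9 stearic acid (octadecanoic acid, 6 equiv)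
Product: 10 2-henicosyl-4-oxo-4H-chromene-5,7-diyl diacetate
Conditions: undivided cell, Pt anode / Pt cathode, constant current (ca. 0.2 A cm−2, ca. 1.5 F per mol of total acid, periodic polarity reversal), Et3N (5 mol % of total CO2H), MeOH, 50 °C
Reagents that add atoms: none
Why: At the Pt anode under high current density the two partially neutralised acids are oxidised to acyloxy radicals that lose CO2 at once, and the resulting heptadecyl and 4-(5,7-diacetoxy-4-oxo-4H-chromen-2-yl)butyl radicals combine in the dense radical layer at the electrode to form the C4'–C5' bond, while the cathode turns the acid protons into H2. The closest known reaction type is the mixed (hetero) Kolbe electrolysis of a fatty acid with an ω-functionalised alkanoic acid such as an adipic half-ester, run with the cheap acid in excess. No ring is closed and no stereocentre is created. Cross- over homo-coupling is only statistical, so 9 is used in six-fold excess: the chromone radical then meets mostly heptadecyl radicals, and the co-formed tetratriacontane is non-polar and should be removable by filtration and a hydrocarbon wash. The step also needs radical coupling to outrun 5-exo attack of the C4' radical on pyranone C2, over-oxidation to a carbocation and oxidation of the aromatic ring; the substrate secures this because both radicals are primary and unstabilised, C2 is fully substituted and oxygen-bearing (a slow 5-exo acceptor), and the diacetylated benzo-γ-pyrone is too electron-poor to be oxidised before the carboxylates. At the Pt cathode proton discharge from the excess acid is far easier than reduction of the enone, and the aryl acetates see only a carboxylic acid/carboxylate buffer.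

**Step 5**
Reactants: 10 2-henicosyl-4-oxo-4H-chromene-5,7-diyl diacetate
Product: 11 2-henicosyl-5,7-dihydroxy-4H-chromen-4-one
Conditions: conc. HCl (cat.), MeOH / THF (1:1), 55 °C
Reagents that add atoms: none
Why: Acid-catalysed transesterification (methanolysis) of the two aryl acetates should release both phenols as methyl acetate forms; the chromone ring is inert to dilute acid and the saturated chain is unaffected.

**Compound list**
1 | 2',4',6'-trihydroxyacetophenone | CC(=O)c1c(O)cc(O)cc1O | starting material
2 | methyl 6-chloro-6-oxohexanoate (methyl adipoyl chloride) | COC(=O)CCCCC(=O)Cl | starting material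
3 | tetralithium salt of 1 (tris-phenoxide and ketone enolate) | [Li+].[Li+].[Li+].[Li+].C=C([O-])c1c([O-])cc([O-])cc1[O-] | intermediate
4 | methyl 6,8-dioxo-8-(2,4,6-trihydroxyphenyl)octanoate | COC(=O)CCCCC(=O)CC(=O)c1c(O)cc(O)cc1O | intermediate
5 | methyl 5-(5,7-dihydroxy-4-oxo-4H-chromen-2-yl)pentanoate | COC(=O)CCCCc1cc(=O)c2c(O)cc(O)cc2o1 | intermediate
6 | 5-(5,7-dihydroxy-4-oxo-4H-chromen-2-yl)pentanoic acid | OC(=O)CCCCc1cc(=O)c2c(O)cc(O)cc2o1 | intermediate
7 | acetic 5-(5,7-diacetoxy-4-oxo-4H-chromen-2-yl)pentanoic anhydride | CC(=O)OC(=O)CCCCc1cc(=O)c2c(OC(C)=O)cc(OC(C)=O)cc2o1 | intermediate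
8 | 5-(5,7-diacetoxy-4-oxo-4H-chromen-2-yl)pentanoic acid | OC(=O)CCCCc1cc(=O)c2c(OC(C)=O)cc(OC(C)=O)cc2o1 | intermediate
9 | stearic acid (octadecanoic acid) | CCCCCCCCCCCCCCCCCC(=O)O | starting material
10 | 2-henicosyl-4-oxo-4H-chromene-5,7-diyl diacetate | CCCCCCCCCCCCCCCCCCCCCc1cc(=O)c2c(OC(C)=O)cc(OC(C)=O)cc2o1 | intermediate
11 | 2-henicosyl-5,7-dihydroxy-4H-chromen-4-one | CCCCCCCCCCCCCCCCCCCCCc1cc(=O)c2c(O)cc(O)cc2o1 | target

**Step count**
Total steps: 5. Longest linear sequence: 5 steps (1 → 4 → 6 → 8 → 10 → 11).

**Steps most likely to fail**

Step 4. The cross-coupling may be eroded by homo-coupling, by passivation of the anode with deposited hydrocarbon, or by partial loss of an aryl acetate followed by anodic oxidation of the freed phenol. The fallback replaces the anodic radical–radical coupling by a reductive nickel-catalysed decarboxylative alkyl–alkyl coupling; it sets out from 8 and comes back at 10. Acid 8 would be condensed with N-hydroxyphthalimide (DIC, cat. DMAP, CH2Cl2) to the redox-active ester 1,3-dioxoisoindolin-2-yl 5-(5,7-diacetoxy-4-oxo-4H-chromen-2-yl)pentanoate F1. In parallel, purchased 1-bromoheptadecane (CCCCCCCCCCCCCCCCCBr) would be converted with Mg in THF into heptadecylmagnesium bromide F2 and then, with ZnCl2 (0.5 equiv), fully transmetallated to diheptadecylzinc F3. Negishi-type coupling of F1 with F3 (NiCl2·glyme, 4,4'-di-tert-butyl-2,2'-bipyridine, THF/DMF, rt) should give 10, which continues with step 5.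

Step 1. O-acylation of the phenoxides, ketene formation from the enolisable acid chloride, or poor solubility of the polylithiated species may compete with C-acylation. The fallback is a two-stage Baker–Venkataraman sequence (intramolecular O→C acyl transfer in place of intermolecular enolate acylation); it sets out from 1 and comes back at 6. Compound 1 would be O-acylated three times with 2 (3.3 equiv, Et3N, cat. DMAP, CH2Cl2) to 2-acetylbenzene-1,3,5-triyl tris(6-methoxy-6-oxohexanoate) F4. Treatment with LiHMDS (THF, −78 → 0 °C) should move one ortho acyl group to the acetyl carbon and give methyl 8-[2-hydroxy-4,6-bis(6-methoxy-6-oxohexanoyloxy)phenyl]-6,8-dioxooctanoate F5. Under the conditions of step 2, F5 should cyclise and lose its remaining aryl and methyl esters by hydrolysis to give 6.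

Step 2. Ester hydrolysis may remain incomplete under the conditions that close the ring. The fallback separates the two events and cleaves the ester by an SN2 dealkylation instead of acyl substitution; it sets out from 4 and comes back at 6. Diketone 4 would be cyclised with cat. H2SO4 in AcOH at 80 °C and the chromone methyl ester 5 isolated. LiI in refluxing pyridine followed by dilute HCl should then give 6. This fallback makes no compound outside the compound list (F0).

**Further compounds**
F1 | step 4 | 1,3-dioxoisoindolin-2-yl 5-(5,7-diacetoxy-4-oxo-4H-chromen-2-yl)pentanoate | O=C(CCCCc1cc(=O)c2c(OC(C)=O)cc(OC(C)=O)cc2o1)ON1C(=O)c2ccccc2C1=O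
F2 | step 4 | heptadecylmagnesium bromide | CCCCCCCCCCCCCCCCC[Mg]Br
F3 | step 4 | diheptadecylzinc | CCCCCCCCCCCCCCCCC[Zn]CCCCCCCCCCCCCCCCC
F4 | step 1 | 2-acetylbenzene-1,3,5-triyl tris(6-methoxy-6-oxohexanoate) | CC(=O)c1c(OC(=O)CCCCC(=O)OC)cc(OC(=O)CCCCC(=O)OC)cc1OC(=O)CCCCC(=O)OC
F5 | step 1 | methyl 8-[2-hydroxy-4,6-bis(6-methoxy-6-oxohexanoyloxy)phenyl]-6,8-dioxooctanoate | COC(=O)CCCCC(=O)CC(=O)c1c(O)cc(OC(=O)CCCCC(=O)OC)cc1OC(=O)CCCCC(=O)OC
F0 | step 2 | none | none
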